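## The problem

The target is a seco-elemane: a single cyclohexane (C5–C10) with five contiguous stereocentres and no second ring to lean on. C10 is quaternary (C14 methyl on the β face, C1=C2 vinyl on the α face) and C5 carries the hydroxymethyl-vinyl arm C4(=C3)C15 on the α face. C6–O, C7–C11 and C8–O are all β, so in the only reasonable chair the C7 acrylic acid arm is axial between two equatorial oxygens; this less stable arrangement must be set kinetically and C7 must never sit next to a carbonyl. The free α-methylene acid C12 is cis to both C6–OH and C8–O and closes to a γ-lactone under acid or base. The C8 ester is a 3,4-dihydroxy-2-methylenebutanoate, which lactonises and releases the core above pH 7, and the three further alkenes forbid late hydrogenation or radical steps. C10, C5 and C6 can be set in one bond-forming event and C7/C8 derived from them; the side-chain carbinol is remote and must come from the chiral pool, and nothing in the ring fixes its absolute configuration, so a removable external stereocentre is needed. The enabling feature is that C9–C8–C7–C6 carries oxygen at C8 and C6 like a 1,3-dioxygenated diene, that C10 and C5 carry cis one-carbon arms (C1, C4) that can be the two ends of a butenolide, and that C14 on C10 is cis-1,3 to the C8 oxygen and can be tied to it through silicon.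

## Retrosynthesis

**Unmasking (40 from 38 and 37).** Only O–Si, O–CH2Ar and O–tBu bonds are cut. The end of the route may use only buffered fluoride and a silyl triflate, so C6–OH and the side-chain diol are TBS ethers and C12 is a tert-butyl ester, which resists both neighbouring hydroxyls and organolithiums and leaves as a silyl ester. C15–OH is a PMB ether, because its oxygen arrives on a carbanion that cannot carry silicon; it is removed oxidatively from 37 to give 38.

**C8–O acyl bond (37 from 29 and 36).** This is the one convergent cut, and it puts the base-labile side chain on last. Acid 36 is four carbons with one stereocentre and comes from (R)-3-hydroxy-γ-butyrolactone 30 through the α-methylene lactone 33. Building the side chain on a C8 acrylate instead would leave its carbinol uncontrolled. The forward step must acylate a flanked secondary alcohol without base-induced lactonisation.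

**C11=C13 (29 from 28 from 25).** The exocyclic methylene is cut back to the CH2CO2tBu arm of 25. It is introduced only after the C4 lactone is gone, whose α-proton would compete, and before the C8 oxygen is freed.

**C1=C2, C3=C4 and C4–C15 (25 from 24, 23, 20 and 22).** Both alkenes are cut to the 1,4-keto aldehyde 24, which comes from a single addition of the PMB-oxymethyl carbanion from stannane 22 to the cis-fused C1–O–C4 lactone 20. Lactone 20 holds both arms in masked form and keeps them cis. The forward addition must choose the lactone over the tert-butyl ester and stop after one addition.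

**C1 acetal and C14–O (20 from 17, 16 and 14).** The C14 methyl group is cut to a hydroxymethyl group, the price of the tether. Deoxygenation is placed before any alkene exists, because a C14 radical next to a vinyl group would rearrange. The menthyloxy group on C1 is removed only afterwards, so that the reduced C1–OH is the only hydroxyl that can relactonise on to C4.

**C7–H and C8–H (13 from 12); tether (14 from 13).** The two hydrogens are cut to the bridgehead enol ether of 12. Inside the bridge O8 must stay cis to C14, so syn addition of hydrogen from the open face fixes C8 and C7 together. A C8 ketone is never formed, which matters because C7 would epimerise to the wrong, more stable configuration next to it.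

**C9–C10 and C5–C6 (12 from 11), the key cut.** Cutting both bonds opens the ring to a 1,3-bis(silyloxy)diene and a butenolide. An intermolecular version would fail twice: the β,β-disubstituted butenolide is a poor dienophile, and the endo rule would place the lactone carbonyl cis to the C6 oxygen. Tying C14–O to the C8 oxygen through a diisopropylsilicon unit makes the reaction intramolecular and forces the C14 arm endo and the lactone exo. The absolute sense is supplied by a menthyloxy acetal at C1, which the diene must avoid.

**Silaketal and its halves (11 from 5 and 9; 5 from 4 and 1; 9 from 7, 6 and 8).** The silaketal is cut at both Si–O bonds into enone 5 and alcohol 9. Formylating a levulinate would be the shortest way to 5 on paper, but methyl ketones with a chain longer than ethyl are formylated mainly at the methyl group. The C7–C8 bond is therefore made by acetylating the enamine of aldehyde 1, where only one carbon can react, giving 4. Butenolide 9 comes from 3-furanmethanol 6 by photo-oxygenation to 7 and acetal exchange with (−)-menthol 8.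

## Roads not taken

Alternative 1: The cut is at both alkene arms, back to a C1=C4 cyclobutene. In the forward direction the cis-fused bicyclo[4.2.0]octene A1 is opened with ethylene and the second-generation Grubbs catalyst to the diene A2.
- Merits: strain-driven ring-opening metathesis is reliable, it reveals the vinyl and the silyloxymethyl-vinyl arm in one step, and the ring fusion guarantees that they are cis. No C14 deoxygenation is needed. In this respect it is better than the chosen plan, which spends steps 13–15 on the same two arms and steps 9–10 on C14.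
- Weak points: A2 carries only C10, C5 and a C6 oxygen of the wrong configuration. C7 and C8 are bare methylenes, so the all-cis C6/C7/C8 triad with its axial acrylic acid arm, the real difficulty of the target, would have to be built afterwards on an unactivated ring in the presence of two alkenes.
- Comparison: the chosen plan sets against it that all five ring stereocentres come from two operations (steps 6 and 7) whose outcome is enforced by geometry.

Alternative 2: The cut is the C6–C7 bond. In the forward direction CrCl2 (divalent chromium) turns the (Z)-2-(bromomethyl)enoate of the open-chain aldehyde A3 into an allylchromium, whose γ-carbon adds to the C6 aldehyde and closes the ring to the hydroxy ester A4.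
- Merits: the α-methylene ester is formed directly, so no step like step 16 is needed. Ring closure sets C6 and C7 together, and the protecting groups of A4 are nearly those of the end game. Its end game is shorter than the chosen one.
- Weak points: the required outcome (C6–OH cis to an axial C7 arm that is also cis to C8–O) is not the one a chair-like transition state with equatorial substituents favours. A4 is a γ-hydroxy α-methylene ester that tends to lactonise, the very reaction the target must avoid. A3, with a quaternary stereocentre next to a tertiary one in an open chain, needs its own long stereocontrolled synthesis.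
- Comparison: the chosen plan pays with an ester methylenation and a deoxygenation, but it obtains the quaternary centre and its neighbours from a cycloaddition of two small, easily made partners.

Alternative 3: The cut is the C9–C10 bond, with the O–C2 bond re-formed. In the forward direction the 2-methylene-oxocene A5 undergoes a Claisen rearrangement on heating and contracts to the cyclohexanone A6.
- Merits: C10 is made with its vinyl group and methyl group directly, with no deoxygenation, no lactone opening and no aldehyde olefination. The C8 oxygen appears as a ketone, and chirality is relayed from C5–C7. For C10 it is more economical than the chosen plan.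
- Weak points: A5 is an eight-membered cyclic enol ether with three contiguous stereocentres and a trisubstituted Z alkene, which is costly to close and to methylenate. The chair or boat transition state decides C10. In A6 the C7 arm sits next to the C8 ketone in its less stable orientation, so epimerisation threatens during the rearrangement and the reduction, and that reduction must also give the equatorial alcohol.
- Comparison: the chosen plan sets against it that C7 never has a neighbouring carbonyl and that C8 is fixed by a constraint, not by reagent selectivity.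

Key step: step 6

Remarks before the steps:
- Locants C1–C15 are the elemane locants used above; primes mark the C8 ester side chain. β is the ring face that carries C14, α the opposite face.
- Assumption: tert-butyl 4-oxobutanoate (1), (tributylstannyl)methanol (21), (R)-3-hydroxy-γ-butyrolactone (30) and diisopropylsilyl bis(trifluoromethanesulfonate) are taken as catalogue chemicals.
- Assumption: hydroxy ketone 23 is drawn open-chain; it will equilibrate with its cyclic hemiketal, which does not affect step 14.

## Route

Step 1
Reactants: 1 tert-butyl 4-oxobutanoate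
Product: 4 tert-butyl (3Z)-3-(hydroxymethylene)-4-oxopentanoate (enol form of tert-butyl 3-formyl-4-oxopentanoate), via morpholine enamine 2 (not isolated), via acetylated enaminone 3 (not isolated)
Conditions: morpholine, K2CO3, toluene, 0 °C; then AcCl, Et3N, CH2Cl2, 0 → 25 °C; then 1 M aq. HCl, THF, 0 °C
Reagents that add atoms: acetyl chloride CC(=O)Cl; water O
Why: Stork enamine C-acylation; the aldehyde enamine can only be acylated at the carbon that becomes C7, which fixes the branched β-keto aldehyde that Claisen formylation of a levulinate would not give. Cold dilute acid hydrolyses the vinylogous amide and spares the tert-butyl ester.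

Step 2
Reactants: 4 tert-butyl (3Z)-3-(hydroxymethylene)-4-oxopentanoate
Product: 5 tert-butyl (3E)-3-[(tert-butyldimethylsilyloxy)methylene]-4-oxopentanoate
Conditions: TBSCl, imidazole, CH2Cl2, 0 → 25 °C
Reagents that add atoms: tert-butyldimethylsilyl chloride CC(C)(C)[Si](C)(C)Cl
Why: O-silylation of the enolised aldehyde of a β-keto aldehyde. The push–pull alkene equilibrates easily and the E isomer (silyloxy trans to acetyl, the later "outside" position of the diene) is the expected thermodynamic product, as for the parent 4-silyloxybut-3-en-2-ones.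

Step 3
Reactants: 6 3-furanmethanol
Product: 7 5-hydroxy-4-(hydroxymethyl)furan-2(5H)-one (racemic hemiacetal)
Conditions: O2, visible light, tetraphenylporphyrin (cat.), iPr2NEt, CH2Cl2, −78 → 25 °C
Reagents that add atoms: oxygen O=O
Why: [4+2] addition of singlet oxygen to the furan followed by base-induced (Kornblum–DeLaMare type) fragmentation of the endoperoxide. The hindered amine removes the ring proton remote from the substituent, so the hydroxymethyl group ends β to the lactone carbonyl, as in the known oxidation of 3-alkylfurans.

Step 4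
Reactants: 7 5-hydroxy-4-(hydroxymethyl)furan-2(5H)-one; 8 (−)-menthol
Product: 9 (5R)-4-(hydroxymethyl)-5-[(1R,2S,5R)-menthyloxy]furan-2(5H)-one
Conditions: 8 (3 equiv), camphorsulfonic acid (cat.), toluene, 80 °C, water removed; 5R epimer isolated by crystallisation or chromatography, 5S epimer re-equilibrated with the same acid
Reagents that add atoms: none
Why: Acid-catalysed acetal exchange through the acyloxocarbenium ion, the standard entry to 5-menthyloxybutenolides. The two C5 epimers are diastereomers that interconvert under the acid, so the unwanted one can be recycled; excess menthol suppresses self-condensation through the primary hydroxyl.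

Step 5
Reactants: 5 tert-butyl (3E)-3-[(tert-butyldimethylsilyloxy)methylene]-4-oxopentanoate; 9 (5R)-4-(hydroxymethyl)-5-menthyloxyfuran-2(5H)-one
Product: 11 diisopropylsilyl-linked triene (silaketal of the C8 dienol of 5 and the hydroxymethyl group of 9), via dienyl silyl triflate 10 (not isolated)
Conditions: 5 (1.1 equiv), Et3N (3 equiv), iPr2Si(OTf)2 (1.1 equiv), CH2Cl2, −78 → 0 °C; then 9 (1.0 equiv), 0 °C; filtration through Et3N-deactivated silica
Reagents that add atoms: diisopropylsilyl bis(trifluoromethanesulfonate) CC(C)[Si](OS(=O)(=O)C(F)(F)F)(OS(=O)(=O)C(F)(F)F)C(C)C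
Why: Soft enolisation: the silyl triflate binds the ketone oxygen and Et3N removes a methyl (C9) proton, the ester methylene not being acidified by the vinylogous oxocarbenium ion. The hindered monotriflate 10 then silylates the primary alcohol of 9, the usual way to unsymmetrical silaketals; 9 is added last, so no free silyl triflate is left to enolise the butenolide and scramble the acetal centre.

Step 6
Reactants: 11 diisopropylsilyl-linked triene
Product: 12 bridged cycloadduct (bicyclo[4.3.1] silaketal with C7=C8 bridgehead enol ether, cis-fused C1–O–C4 menthyloxy lactone on the α face, C6 β-OTBS)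
Conditions: toluene (0.01 M), 2,6-di-tert-butyl-4-methylpyridine (0.2 equiv), BHT (trace), 120 °C, sealed vessel
Reagents that add atoms: none
Why: On heating, the 1,3-bis(silyloxy)diene C9=C8–C7=C6 and the butenolide alkene C5=C10 combine in a concerted, asynchronous normal-demand [4+2] cycloaddition that forms C9–C10 and C5–C6; the nucleophilic diene terminus C9 meets the lactone β-carbon C10, so polarity and tether ask for the same regiochemistry. The closest known reaction type is the silicon-tethered type 2 intramolecular Diels–Alder reaction of 2-silyloxydienes with allylic-alcohol dienophiles, which gives bridgehead enol ethers, together with thermal additions of silyloxydienes to 5-menthyloxybutenolides. The cyclohexene C5–C10 closes by the cycloaddition itself, and the seven-membered 1,3-dioxa-2-silepane (C8–O–Si–O–C14–C10–C9) closes through the same C9–C10 bond in the bridged mode, giving a bicyclo[4.3.1]decene with the C7=C8 double bond at the bridgehead. C10 and C5 follow from suprafacial addition to the ring alkene, which keeps C1 and C4 cis. C6 is set because the tethered C14 arm can only lie under the diene (endo), which puts the lactone carbonyl exo and brings the outside (E) silyloxy group cis to C14 and trans to C4. The absolute sense comes from the C1 acetal: the diene adds to the face anti to the menthyloxy group, as in all cycloadditions of this auxiliary, and here the new quaternary centre C10 is directly next to it. The step needs regio-, endo/exo-, π-facial and diene-geometry control, secured in turn by the tether, again the tether, the 5R acetal and the E enol ether; the β,β-disubstituted butenolide reacts at all only because the reaction is intramolecular and the diene is doubly oxygenated.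

Step 7
Reactants: 12 bridged cycloadduct
Product: 13 saturated bridged silaketal (H7 and H8 α; C7 CH2CO2tBu and C8–O β)
Conditions: H2 (50 bar), Rh/Al2O3 (5 wt %), EtOAc, 25 °C
Reagents that add atoms: none
Why: Heterogeneous syn hydrogenation of the twisted tetrasubstituted enol ether from the α face, the β face being covered by the silaketal bridge; rhodium is chosen because it saturates enol ethers with little C–O hydrogenolysis. Because O8 must stay cis to C14 inside the bridge, H8 is α and syn addition makes H7 α as well, which gives the all-cis C6/C7/C8 array.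

Step 8
Reactants: 13 saturated bridged silaketal
Product: 14 C8,C14-diol (C6–OTBS, menthyloxy lactone and tert-butyl ester intact)
Conditions: HF·pyridine, pyridine, THF, 0 °C
Reagents that add atoms: none
Why: Fluoride cleaves the dialkoxydiisopropylsilane (two Si–O bonds, more electrophilic silicon) much faster than the flanked secondary TBS ether, as in the routine removal of cyclic dialkylsilylene groups beside TBS ethers. The pyridine buffer spares the acetal and the tert-butyl ester.

Step 9
Reactants: 14 C8,C14-diol
Product: 16 C14 O-phenyl thionocarbonate C8 triethylsilyl ether, via thionocarbonate alcohol 15 (not isolated)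
Conditions: PhOC(S)Cl (1.1 equiv), pyridine, CH2Cl2, −20 → 0 °C; then 2,6-lutidine, Et3SiOTf, −78 → 0 °C
Reagents that add atoms: O-phenyl chlorothionoformate S=C(Cl)Oc1ccccc1; triethylsilyl trifluoromethanesulfonate CC[Si](CC)(CC)OS(=O)(=O)C(F)(F)F
Why: The primary hydroxyl is thioacylated selectively over the flanked secondary C8–OH, which is then silylated in the same flask. The TES ether keeps O8 from lactonising on to C12 and from being oxidised in the later steps.

Step 10
Reactants: 16 C14 O-phenyl thionocarbonate C8 triethylsilyl ether
Product: 17 C14-methyl menthyloxy lactone (C8–OTES, C6–OTBS)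
Conditions: Bu3SnH (2 equiv), AIBN (0.2 equiv), toluene, 110 °C
Reagents that add atoms: none
Why: Barton–McCombie deoxygenation. It is run at this point because the molecule has no alkene that the primary C14 radical could add to or shift, and the radical has no 1,5-hydrogen within reach on its face.

Step 11
Reactants: 17 C14-methyl menthyloxy lactone
Product: 20 cis-fused C1–O–C4 γ-lactone (C1 now CH2), via lithium aldehyde carboxylate 18 (not isolated), via lithium hydroxy carboxylate 19 (not isolated)
Conditions: LiOH, THF/H2O, 0 → 25 °C; then NaBH4, 0 °C; then AcOH to pH 4, 25 °C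
Reagents that add atoms: lithium hydroxide [Li+].[OH-] (its oxygen can remain as the lactone carbonyl oxygen)
Why: Saponification of the acetal-type ester releases menthol and C1 as a non-enolisable aldehyde, NaBH4 reduces it, and the γ-hydroxy acid relactonises on acidification. With C14 now a methyl group only the cis-fused lactone can form; the tert-butyl ester and both silyl ethers tolerate cold LiOH.

Step 12
Reactants: 21 (tributylstannyl)methanol
Product: 22 tributyl[(4-methoxybenzyloxy)methyl]stannane
Conditions: NaH, THF/DMF, 0 °C; 4-MeOC6H4CH2Cl, Bu4NI (cat.), 25 °C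
Reagents that add atoms: 4-methoxybenzyl chloride COc1ccc(CCl)cc1
Why: Williamson etherification of the primary alkoxide. The carbon–tin bond is inert to these conditions.

Step 13
Reactants: 20 cis-fused C1–O–C4 γ-lactone; 22 tributyl[(4-methoxybenzyloxy)methyl]stannane
Product: 23 C1-hydroxy C4-ketone bearing C15–OPMB
Conditions: 22 (1.5 equiv), n-BuLi (1.45 equiv), THF, −78 °C; then 20, −78 °C; AcOH quench at −78 °C
Reagents that add atoms: none
Why: Tin–lithium exchange gives the α-alkoxymethyllithium, which adds once to the γ-lactone because the lithium hemiketalate persists at −78 °C; it is faster than attack on or deprotonation of the tert-butyl ester. C5, now α to a ketone, already has the more stable equatorial (α) arm.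

Step 14
Reactants: 23 C1-hydroxy C4-ketone
Product: 24 C1-aldehyde C4-ketone
Conditions: Dess–Martin periodinane, NaHCO3, CH2Cl2, 0 → 25 °C
Reagents that add atoms: none
Why: Dess–Martin oxidation of the neopentyl primary alcohol of the open-chain tautomer; the hemiketal hydroxyl is tertiary and cannot be oxidised. The aldehyde has no α-hydrogen.

Step 15
Reactants: 24 C1-aldehyde C4-ketone
Product: 25 C10-vinyl C5-[3-(4-methoxybenzyloxy)prop-1-en-2-yl] diene
Conditions: Ph3PCH3Br (6 equiv), KOtBu (5.5 equiv), THF, 0 °C; 24 added at −78 °C, then → 50 °C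
Reagents that add atoms: methyltriphenylphosphonium bromide C[P+](c1ccccc1)(c1ccccc1)c1ccccc1.[Br-]
Why: Double Wittig methylenation forms C1=C2 and C4=C3. The aldehyde reacts at low temperature before any enolate can add to it, and the α-alkoxy ketone follows on warming with excess salt-free ylide.

Step 16
Reactants: 25 diene tert-butyl ester
Product: 28 C7 tert-butyl acrylate (C11=C13 in place), via Mannich base 26 (not isolated), via trimethylammonium iodide 27 (not isolated)
Conditions: LiN(iPr)2, THF, −78 °C; CH2=NMe2+ I−, −78 → 25 °C; then MeI, CH2Cl2, 25 °C; then DBU, 0 °C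
Reagents that add atoms: Eschenmoser's salt C=[N+](C)C.[I-]
Why: The ester enolate (the only acidic site left) undergoes a Mannich reaction; quaternisation and E1cB loss of trimethylamine give the α-methylene ester. C7 is not touched, so its axial configuration is kept.

Step 17
Reactants: 28 C7 tert-butyl acrylate
Product: 29 C8 alcohol
Conditions: HF·pyridine, pyridine, THF, 0 °C
Reagents that add atoms: none
Why: The triethylsilyl ether is cleaved far faster than the flanked secondary TBS ether under buffered fluoride. The tert-butyl ester is too poor an acyl donor to lactonise on to the freed hydroxyl under these conditions.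

Step 18
Reactants: 30 (R)-3-hydroxy-γ-butyrolactone
Product: 33 (R)-4-hydroxy-3-methylenedihydrofuran-2(3H)-one, via aminomethyl lactone 31 (not isolated), via ammonium iodide 32 (not isolated)
Conditions: LiN(iPr)2 (2.2 equiv), THF, −78 → −40 °C; CH2=NMe2+ I−, −78 → 0 °C; AcOH; then MeI, CH2Cl2, 25 °C; then DBU, 0 °C
Reagents that add atoms: Eschenmoser's salt C=[N+](C)C.[I-]
Why: The alkoxide enolate dianion of the β-hydroxy lactone (Frater–Seebach type) does not eliminate and is aminomethylated at the α-carbon; quaternisation and elimination give the α-methylene lactone. The carbinol centre is not involved.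

Step 19
Reactants: 33 (R)-4-hydroxy-3-methylenedihydrofuran-2(3H)-one
Product: 36 (3R)-3,4-bis(tert-butyldimethylsilyloxy)-2-methylenebutanoic acid, via lithium carboxylate 34 (not isolated), via tris-silyl compound 35 (not isolated)
Conditions: LiOH (1.05 equiv), THF/H2O, 0 °C; evaporation; TBSCl, imidazole, DMF, 25 °C; then AcOH/THF/H2O, 25 °C
Reagents that add atoms: lithium hydroxide [Li+].[OH-]; tert-butyldimethylsilyl chloride CC(C)(C)[Si](C)(C)Cl
Why: Saponification opens the lactone; the dihydroxy carboxylate is never acidified, since it would relactonise, but is persilylated directly. The labile silyl ester is then hydrolysed selectively, leaving the two TBS ethers.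

Step 20
Reactants: 29 C8 alcohol; 36 (3R)-3,4-bis(tert-butyldimethylsilyloxy)-2-methylenebutanoic acid
Product: 37 C8 ester (fully protected target)
Conditions: 36 (1.5 equiv), 2,4,6-Cl3C6H2COCl, Et3N, toluene, 25 °C; then 29, DMAP, toluene, 25 → 40 °C
Reagents that add atoms: none
Why: Yamaguchi esterification through the mixed anhydride and the acylpyridinium ion, a standard answer for hindered secondary alcohols. The acid has no α-hydrogen, so no ketene or epimerisation pathway exists.

Step 21
Reactants: 37 C8 ester
Product: 38 C15 allylic alcohol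
Conditions: DDQ, CH2Cl2/pH 7 phosphate buffer, 0 °C
Reagents that add atoms: none
Why: Oxidative cleavage of the PMB ether by hydride abstraction and hydrolysis of the oxocarbenium ion. The isolated and electron-poor alkenes, silyl ethers and esters are inert to buffered DDQ.

Step 22
Reactants: 38 C15 allylic alcohol
Product: 40 target acid, via bis(trimethylsilyl) intermediate 39 (not isolated)
Conditions: Me3SiOTf, 2,6-lutidine, CH2Cl2, 0 °C; then HF·pyridine, pyridine, THF, 0 → 25 °C
Reagents that add atoms: none
Why: The silyl triflate converts the tert-butyl ester into a trimethylsilyl ester with loss of isobutene and caps C15–OH. Buffered fluoride then removes every silicon group at once, so the acid-sensitive hydroxy acid and the base-sensitive side-chain ester never meet strong acid or base.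

## Compound list

1 | tert-butyl 4-oxobutanoate | O=CCCC(=O)OC(C)(C)C | starting material
2 | tert-butyl (3E)-4-(morpholin-4-yl)but-3-enoate | O=C(OC(C)(C)C)C/C=C/N1CCOCC1 | intermediate
3 | tert-butyl 3-(morpholin-4-ylmethylene)-4-oxopentanoate | CC(=O)C(CC(=O)OC(C)(C)C)=CN1CCOCC1 | intermediate
4 | tert-butyl (3Z)-3-(hydroxymethylene)-4-oxopentanoate | CC(=O)/C(CC(=O)OC(C)(C)C)=C\O | intermediate
5 | tert-butyl (3E)-3-[(tert-butyldimethylsilyloxy)methylene]-4-oxopentanoate | CC(=O)/C(CC(=O)OC(C)(C)C)=C/O[Si](C)(C)C(C)(C)C | intermediate
6 | 3-furanmethanol | OCc1ccoc1 | starting material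
7 | 5-hydroxy-4-(hydroxymethyl)furan-2(5H)-one, racemic | OCC1=CC(=O)OC1O | intermediate
8 | (−)-menthol, (1R,2S,5R) | C[C@@H]1CC[C@H]([C@@H](C1)O)C(C)C | starting material
9 | (5R)-4-(hydroxymethyl)-5-[(1R,2S,5R)-menthyloxy]furan-2(5H)-one | OCC1=CC(=O)O[C@H]1O[C@@H]2C[C@H](C)CC[C@H]2C(C)C | intermediate
10 | dienyl(diisopropyl)silyl triflate of 5 (C8 enol ether) | C=C(O[Si](C(C)C)(C(C)C)OS(=O)(=O)C(F)(F)F)/C(CC(=O)OC(C)(C)C)=C/O[Si](C)(C)C(C)(C)C | intermediate
11 | diisopropylsilyl-linked triene: (E)-dienyl silyl ether (C6 OTBS, C7 CH2CO2tBu, C8 O–Si) joined to the hydroxymethyl group of 9 | C=C(O[Si](C(C)C)(C(C)C)OCC1=CC(=O)O[C@H]1O[C@@H]2C[C@H](C)CC[C@H]2C(C)C)/C(CC(=O)OC(C)(C)C)=C/O[Si](C)(C)C(C)(C)C | intermediate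
12 | bridged cycloadduct: C14–O–Si–O–C8 bridge (β), C7=C8 bridgehead enol ether, cis-fused C1–O–C4 lactone (α) with menthyloxy on C1, C6 β-OTBS | [C@H]3(O[C@@H]4C[C@H](C)CC[C@H]4C(C)C)[C@]1(CO[Si](C(C)C)(C(C)C)O2)CC2=C(CC(=O)OC(C)(C)C)[C@@H](O[Si](C)(C)C(C)(C)C)[C@@H]1C(=O)O3 | intermediate
13 | saturated bridged silaketal: as 12 with H7 and H8 α | [C@H]3(O[C@@H]4C[C@H](C)CC[C@H]4C(C)C)[C@]1(CO[Si](C(C)C)(C(C)C)O2)C[C@@H]2[C@@H](CC(=O)OC(C)(C)C)[C@@H](O[Si](C)(C)C(C)(C)C)[C@@H]1C(=O)O3 | intermediate
14 | C8,C14-diol: C8 β-OH, C14 CH2OH, C6 β-OTBS, menthyloxy lactone | [C@H]3(O[C@@H]4C[C@H](C)CC[C@H]4C(C)C)[C@]1(CO)C[C@@H](O)[C@@H](CC(=O)OC(C)(C)C)[C@@H](O[Si](C)(C)C(C)(C)C)[C@@H]1C(=O)O3 | intermediate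
15 | C14 O-phenyl thionocarbonate of 14, C8–OH free | [C@H]3(O[C@@H]4C[C@H](C)CC[C@H]4C(C)C)[C@]1(COC(=S)Oc5ccccc5)C[C@@H](O)[C@@H](CC(=O)OC(C)(C)C)[C@@H](O[Si](C)(C)C(C)(C)C)[C@@H]1C(=O)O3 | intermediate
16 | C14 O-phenyl thionocarbonate, C8 β-OTES | [C@H]3(O[C@@H]4C[C@H](C)CC[C@H]4C(C)C)[C@]1(COC(=S)Oc5ccccc5)C[C@@H](O[Si](CC)(CC)CC)[C@@H](CC(=O)OC(C)(C)C)[C@@H](O[Si](C)(C)C(C)(C)C)[C@@H]1C(=O)O3 | intermediate
17 | C14-methyl menthyloxy lactone, C8 β-OTES, C6 β-OTBS | [C@H]3(O[C@@H]4C[C@H](C)CC[C@H]4C(C)C)[C@]1(C)C[C@@H](O[Si](CC)(CC)CC)[C@@H](CC(=O)OC(C)(C)C)[C@@H](O[Si](C)(C)C(C)(C)C)[C@@H]1C(=O)O3 | intermediate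
18 | lithium C4-carboxylate with C1 aldehyde | O=C[C@]1(C)C[C@@H](O[Si](CC)(CC)CC)[C@@H](CC(=O)OC(C)(C)C)[C@@H](O[Si](C)(C)C(C)(C)C)[C@@H]1C(=O)[O-].[Li+] | intermediate
19 | lithium C4-carboxylate with C1 CH2OH | OC[C@]1(C)C[C@@H](O[Si](CC)(CC)CC)[C@@H](CC(=O)OC(C)(C)C)[C@@H](O[Si](C)(C)C(C)(C)C)[C@@H]1C(=O)[O-].[Li+] | intermediate
20 | cis-fused C1–O–C4 γ-lactone: C10 β-methyl, C8 β-OTES, C7 β-CH2CO2tBu, C6 β-OTBS | C3[C@]1(C)C[C@@H](O[Si](CC)(CC)CC)[C@@H](CC(=O)OC(C)(C)C)[C@@H](O[Si](C)(C)C(C)(C)C)[C@@H]1C(=O)O3 | intermediate
21 | (tributylstannyl)methanol | CCCC[Sn](CCCC)(CCCC)CO | starting material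
22 | tributyl[(4-methoxybenzyloxy)methyl]stannane | CCCC[Sn](CCCC)(CCCC)COCc1ccc(OC)cc1 | intermediate
23 | C1-hydroxy C4-ketone: C10 CH2OH (α), C5 α-C(=O)CH2OPMB | OC[C@]1(C)C[C@@H](O[Si](CC)(CC)CC)[C@@H](CC(=O)OC(C)(C)C)[C@@H](O[Si](C)(C)C(C)(C)C)[C@@H]1C(=O)COCc2ccc(OC)cc2 | intermediate
24 | C1-aldehyde C4-ketone | O=C[C@]1(C)C[C@@H](O[Si](CC)(CC)CC)[C@@H](CC(=O)OC(C)(C)C)[C@@H](O[Si](C)(C)C(C)(C)C)[C@@H]1C(=O)COCc2ccc(OC)cc2 | intermediate
25 | diene: C10 α-vinyl, C5 α-C(=CH2)CH2OPMB, C7 β-CH2CO2tBu | C=C[C@]1(C)C[C@@H](O[Si](CC)(CC)CC)[C@@H](CC(=O)OC(C)(C)C)[C@@H](O[Si](C)(C)C(C)(C)C)[C@@H]1C(=C)COCc2ccc(OC)cc2 | intermediate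
26 | Mannich base of 25 (C11 CH2NMe2, C11 configuration open) | C=C[C@]1(C)C[C@@H](O[Si](CC)(CC)CC)[C@@H](C(CN(C)C)C(=O)OC(C)(C)C)[C@@H](O[Si](C)(C)C(C)(C)C)[C@@H]1C(=C)COCc2ccc(OC)cc2 | intermediate
27 | trimethylammonium iodide of 26 | C=C[C@]1(C)C[C@@H](O[Si](CC)(CC)CC)[C@@H](C(C[N+](C)(C)C)C(=O)OC(C)(C)C)[C@@H](O[Si](C)(C)C(C)(C)C)[C@@H]1C(=C)COCc2ccc(OC)cc2.[I-] | intermediate
28 | C7 β-C(=CH2)CO2tBu acrylate, C8 β-OTES | C=C[C@]1(C)C[C@@H](O[Si](CC)(CC)CC)[C@@H](C(=C)C(=O)OC(C)(C)C)[C@@H](O[Si](C)(C)C(C)(C)C)[C@@H]1C(=C)COCc2ccc(OC)cc2 | intermediate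
29 | C8 β-alcohol | C=C[C@]1(C)C[C@@H](O)[C@@H](C(=C)C(=O)OC(C)(C)C)[C@@H](O[Si](C)(C)C(C)(C)C)[C@@H]1C(=C)COCc2ccc(OC)cc2 | intermediate
30 | (R)-3-hydroxy-γ-butyrolactone | O=C1C[C@@H](O)CO1 | starting material
31 | (4R)-3-(dimethylaminomethyl)-4-hydroxydihydrofuran-2(3H)-one (C3 open) | CN(C)CC1C(=O)OC[C@@H]1O | intermediate
32 | trimethylammonium iodide of 31 | C[N+](C)(C)CC1C(=O)OC[C@@H]1O.[I-] | intermediate
33 | (4R)-4-hydroxy-3-methylenedihydrofuran-2(3H)-one | C=C1C(=O)OC[C@@H]1O | intermediate
34 | lithium (3R)-3,4-dihydroxy-2-methylenebutanoate | C=C(C(=O)[O-])[C@@H](O)CO.[Li+] | intermediate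
35 | tert-butyldimethylsilyl (3R)-3,4-bis(tert-butyldimethylsilyloxy)-2-methylenebutanoate | C=C(C(=O)O[Si](C)(C)C(C)(C)C)[C@@H](O[Si](C)(C)C(C)(C)C)CO[Si](C)(C)C(C)(C)C | intermediate
36 | (3R)-3,4-bis(tert-butyldimethylsilyloxy)-2-methylenebutanoic acid | C=C(C(=O)O)[C@@H](O[Si](C)(C)C(C)(C)C)CO[Si](C)(C)C(C)(C)C | intermediate
37 | C8 ester: fully protected target (C6 OTBS, C15 OPMB, C12 tert-butyl ester, side-chain bis-TBS) | C=C[C@]1(C)C[C@@H](OC(=O)C(=C)[C@@H](O[Si](C)(C)C(C)(C)C)CO[Si](C)(C)C(C)(C)C)[C@@H](C(=C)C(=O)OC(C)(C)C)[C@@H](O[Si](C)(C)C(C)(C)C)[C@@H]1C(=C)COCc2ccc(OC)cc2 | intermediate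
38 | C15 allylic alcohol | C=C[C@]1(C)C[C@@H](OC(=O)C(=C)[C@@H](O[Si](C)(C)C(C)(C)C)CO[Si](C)(C)C(C)(C)C)[C@@H](C(=C)C(=O)OC(C)(C)C)[C@@H](O[Si](C)(C)C(C)(C)C)[C@@H]1C(=C)CO | intermediate
39 | C12 trimethylsilyl ester, C15 trimethylsilyl ether | C=C[C@]1(C)C[C@@H](OC(=O)C(=C)[C@@H](O[Si](C)(C)C(C)(C)C)CO[Si](C)(C)C(C)(C)C)[C@@H](C(=C)C(=O)O[Si](C)(C)C)[C@@H](O[Si](C)(C)C(C)(C)C)[C@@H]1C(=C)CO[Si](C)(C)C | intermediate
40 | CNP0348657.6: (5S,6S,7S,8R,10S)-6,15-dihydroxy-8-[(3R)-3,4-dihydroxy-2-methylenebutanoyloxy]elema-1,3,11(13)-trien-12-oic acid | C=C[C@]1(C)C[C@@H](OC(=O)C(=C)[C@@H](O)CO)[C@@H](C(=C)C(=O)O)[C@@H](O)[C@@H]1C(=C)CO | target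

## Step count and weakest steps

Total: 22 steps. Longest linear sequence: 17 steps (1, 2, 5–11, 13–17, 20–22).

**Step 6 (key step).** The trisubstituted butenolide may react so slowly that thermal desilylation or E/Z isomerisation of the dienyl ethers outruns the cycloaddition; loss of facial control is the lesser worry. The fallback raises dienophile reactivity with an α-bromine. It sets out from 9: bromine adds across the ring alkene to give the dibromide F1, and Et3N removes HBr to give the 3-bromobutenolide F2. The tether is installed as in step 5 to give the bromo triene F3, whose cycloaddition (α-halo enoates are far better dienophiles) gives the bromo adduct F4. Bu3SnH/AIBN at 80 °C removes the tertiary α-bromine; the planar lactone radical takes hydrogen on the face that keeps the lactone cis-fused, and the route is rejoined at 12.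

**Step 4.** The two acetal epimers may not separate cleanly, and the free hydroxymethyl group can self-condense during acid-catalysed exchange. The fallback does not separate at this stage. It sets out from 7: the epimer mixture (9 with the 5S epimer F5) is taken through steps 5 and 6. The 5S epimer gives the triene F6 and, adding anti to its own menthyloxy group, the adduct F7 with the mirror-image core. 12 and F7 are diastereomers that differ in shape throughout and are separated by crystallisation or chromatography, so the route is rejoined at 12.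

**Step 7.** Uptake by the tetrasubstituted enol ether may be slow, with competing hydrogenolysis or hydrolysis of the Si–O–C8 enol bond; that would open the bridge and lose control of C7. The fallback replaces surface syn addition by radical hydrogen-atom transfer on 12, with tris(dipivaloylmethanato)manganese Mn(dpm)3, PhSiH3 and tert-butyl hydroperoxide in isopropanol. A hydrogen atom adds to C7 from the open α face, and the α-silyloxy radical at C8 takes the second hydrogen on the only face the bridge allows. This method is at its best with hindered electron-rich alkenes; it leads from 12 directly to 13 and makes no new compound F0.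

**Step 10.** β-Scission of the primary, neopentyl C14–O bond may be slow, so that the stannyl adduct radical is reduced instead and alcohol is returned. The fallback uses halogen-atom abstraction and sets out from 14. Exhaustive silylation (Et3SiOTf, 2,6-lutidine) gives the bis(triethylsilyl) ether F8, and PPTS in methanol frees the primary hydroxyl selectively to give the alcohol F9. Tf2O/pyridine gives the neopentyl triflate F10 and NaI in DMF the iodide F11; O8 is silylated throughout, so it cannot close a bicyclic ether on to C14. Bu3SnH/AIBN at 80 °C reduces the C–I bond and rejoins the route at 17.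

**Step 15.** The ylide may enolise the hindered ketone, and the C15 enolate could add to the C1 aldehyde in an intramolecular aldol reaction before methylenation. The fallback never makes the keto aldehyde and sets out from 23. Wittig methylenation of the ketone first gives the primary alcohol F12, Dess–Martin oxidation gives the aldehyde F13, and a second Wittig methylenation rejoins the route at 25.

**Step 22.** The hindered C6 silyl ether is slow to cleave, and during long fluoride treatment C6–OH may lactonise on to the free C12 acid, or the side-chain C4′–OH on to its own ester with loss of the core. The fallback changes the order so that the acid is set free last and without acid; it sets out from 38. Buffered HF·pyridine first gives the tetraol tert-butyl ester F14, in which no free acid is present. Me3SiOTf/2,6-lutidine then converts the ester into the silyl ester while capping every hydroxyl, giving the persilylated ester F15, and methanol at 0 °C releases 40.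

## Further compounds

F1 | step 6 | 3,4-dibromo-4-(hydroxymethyl)-5-menthyloxydihydrofuran-2(3H)-one (new centres open) | OCC1(Br)C(Br)C(=O)O[C@H]1O[C@@H]2C[C@H](C)CC[C@H]2C(C)C
F2 | step 6 | (5R)-3-bromo-4-(hydroxymethyl)-5-[(1R,2S,5R)-menthyloxy]furan-2(5H)-one | OCC1=C(Br)C(=O)O[C@H]1O[C@@H]2C[C@H](C)CC[C@H]2C(C)C
F3 | step 6 | diisopropylsilyl-linked triene from 5 and F2 | C=C(O[Si](C(C)C)(C(C)C)OCC1=C(Br)C(=O)O[C@H]1O[C@@H]2C[C@H](C)CC[C@H]2C(C)C)/C(CC(=O)OC(C)(C)C)=C/O[Si](C)(C)C(C)(C)C
F4 | step 6 | bridged cycloadduct with bromine on C5 | [C@H]3(O[C@@H]4C[C@H](C)CC[C@H]4C(C)C)[C@]1(CO[Si](C(C)C)(C(C)C)O2)CC2=C(CC(=O)OC(C)(C)C)[C@@H](O[Si](C)(C)C(C)(C)C)[C@]1(Br)C(=O)O3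
F5 | step 4 | (5S)-4-(hydroxymethyl)-5-[(1R,2S,5R)-menthyloxy]furan-2(5H)-one | OCC1=CC(=O)O[C@@H]1O[C@@H]2C[C@H](C)CC[C@H]2C(C)C
F6 | step 4 | diisopropylsilyl-linked triene from 5 and F5 | C=C(O[Si](C(C)C)(C(C)C)OCC1=CC(=O)O[C@@H]1O[C@@H]2C[C@H](C)CC[C@H]2C(C)C)/C(CC(=O)OC(C)(C)C)=C/O[Si](C)(C)C(C)(C)C
F7 | step 4 | bridged cycloadduct with mirror-image core and (1R,2S,5R)-menthyl group | [C@@H]3(O[C@@H]4C[C@H](C)CC[C@H]4C(C)C)[C@@]1(CO[Si](C(C)C)(C(C)C)O2)CC2=C(CC(=O)OC(C)(C)C)[C@H](O[Si](C)(C)C(C)(C)C)[C@H]1C(=O)O3
F0 | step 7 | none | none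
F8 | step 10 | C8,C14-bis(triethylsilyl) ether of 14 | [C@H]3(O[C@@H]4C[C@H](C)CC[C@H]4C(C)C)[C@]1(CO[Si](CC)(CC)CC)C[C@@H](O[Si](CC)(CC)CC)[C@@H](CC(=O)OC(C)(C)C)[C@@H](O[Si](C)(C)C(C)(C)C)[C@@H]1C(=O)O3
F9 | step 10 | C14 alcohol, C8 triethylsilyl ether | [C@H]3(O[C@@H]4C[C@H](C)CC[C@H]4C(C)C)[C@]1(CO)C[C@@H](O[Si](CC)(CC)CC)[C@@H](CC(=O)OC(C)(C)C)[C@@H](O[Si](C)(C)C(C)(C)C)[C@@H]1C(=O)O3
F10 | step 10 | C14 triflate, C8 triethylsilyl ether | [C@H]3(O[C@@H]4C[C@H](C)CC[C@H]4C(C)C)[C@]1(COS(=O)(=O)C(F)(F)F)C[C@@H](O[Si](CC)(CC)CC)[C@@H](CC(=O)OC(C)(C)C)[C@@H](O[Si](C)(C)C(C)(C)C)[C@@H]1C(=O)O3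
F11 | step 10 | C14 iodide, C8 triethylsilyl ether | [C@H]3(O[C@@H]4C[C@H](C)CC[C@H]4C(C)C)[C@]1(CI)C[C@@H](O[Si](CC)(CC)CC)[C@@H](CC(=O)OC(C)(C)C)[C@@H](O[Si](C)(C)C(C)(C)C)[C@@H]1C(=O)O3
F12 | step 15 | C1 alcohol with C4=C3 in place | OC[C@]1(C)C[C@@H](O[Si](CC)(CC)CC)[C@@H](CC(=O)OC(C)(C)C)[C@@H](O[Si](C)(C)C(C)(C)C)[C@@H]1C(=C)COCc2ccc(OC)cc2
F13 | step 15 | C1 aldehyde with C4=C3 in place | O=C[C@]1(C)C[C@@H](O[Si](CC)(CC)CC)[C@@H](CC(=O)OC(C)(C)C)[C@@H](O[Si](C)(C)C(C)(C)C)[C@@H]1C(=C)COCc2ccc(OC)cc2
F14 | step 22 | tert-butyl ester of the target | C=C[C@]1(C)C[C@@H](OC(=O)C(=C)[C@@H](O)CO)[C@@H](C(=C)C(=O)OC(C)(C)C)[C@@H](O)[C@@H]1C(=C)CO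
F15 | step 22 | trimethylsilyl ester tetrakis(trimethylsilyl) ether of the target | C=C[C@]1(C)C[C@@H](OC(=O)C(=C)[C@@H](O[Si](C)(C)C)CO[Si](C)(C)C)[C@@H](C(=C)C(=O)O[Si](C)(C)C)[C@@H](O[Si](C)(C)C)[C@@H]1C(=C)CO[Si](C)(C)C
A1 | alternative 1 | cis-fused bicyclo[4.2.0]oct-7-ene: C1=C4 cyclobutene, C10 methyl, C15 OTBS, C6 OTES | C1=C(CO[Si](C)(C)C(C)(C)C)[C@H]2[C@@H](O[Si](CC)(CC)CC)CCC[C@@]12C
A2 | alternative 1 | cis-1-vinyl-2-(silyloxymethyl-vinyl)cyclohexane with C6 triethylsilyl ether | C=C[C@]1(C)CCC[C@H](O[Si](CC)(CC)CC)[C@@H]1C(=C)CO[Si](C)(C)C(C)(C)C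
A3 | alternative 2 | open-chain C6 aldehyde with (Z)-2-(bromomethyl)enoate (allyl ester, C8 OPMB, C15 OTBS) | C=C[C@](C)(C[C@@H](OCc1ccc(OC)cc1)/C=C(\CBr)C(=O)OCC=C)[C@H](C=O)C(=C)CO[Si](C)(C)C(C)(C)C
A4 | alternative 2 | cyclohexane hydroxy ester (C6–OH free, C8 OPMB, C15 OTBS, C12 allyl ester) | C=C[C@]1(C)C[C@@H](OCc2ccc(OC)cc2)[C@@H](C(=C)C(=O)OCC=C)[C@@H](O)[C@@H]1C(=C)CO[Si](C)(C)C(C)(C)C
A5 | alternative 3 | 2-methylene-oxocene (ring O–C8–C7–C6–C5–C10=C1–C2) | C=C1OC/C=C(C)\[C@@H](C(=C)CO[Si](C)(C)C(C)(C)C)[C@H](O[Si](CC)(CC)CC)[C@@H]1C(=C)COCc2ccc(OC)cc2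
A6 | alternative 3 | 3-methyl-3-vinylcyclohexanone (C8 ketone) with C5, C6, C7 substituents | C=C[C@]1(C)CC(=O)[C@@H](C(=C)COCc2ccc(OC)cc2)[C@@H](O[Si](CC)(CC)CC)[C@@H]1C(=C)CO[Si](C)(C)C(C)(C)C
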